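**Strategy.** Everything rests on taking ring A of the isoflavone (C4a, C5, C6, C7, C8, C8a) apart into a 3-methoxy-4-alkylcyclobutenone and a prenyl-substituted siloxyalkyne. Their thermal benzannulation forms C7–C8 and C8a–C4a and re-closes C6–C7 in one operation. It gives the hexasubstituted benzene with its three oxygens already differentiated (C5 OMe, C7 OH, C8a O-silyl), the two carbon chains at C6 and C8 in place, and C4a as the only C–H. The cyclobutenone carries the (S)-configured silyloxy side chain, made from (R)-isopropyloxirane. The lone C4a–H is then lithiated to attach C4, C3 and ring B, and ring C is closed last by a one-carbon insertion.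

Key step: step 8

Assumption: (R)-2-isopropyloxirane of high enantiomeric purity is taken as a purchasable building block; the C4 epimers of the cyclobutenone and the alkene geometries drawn for transient intermediates have no bearing on the outcome.

**Route**

Step 1
Reactants: 1 (R)-2-isopropyloxirane; 2 allylmagnesium bromide
Product: 3 (3S)-2-methylhept-6-en-3-ol
Conditions: 2 (1.3 equiv), CuI (10 mol%), THF, −30 → 0 °C; aq NH4Cl
Reagents that add atoms: none
Why: Copper-catalysed Grignard opening of a monosubstituted epoxide is an SN2 attack at the unsubstituted CH2, so the stereocentre is not touched and the (R)-epoxide carbon becomes the (S)-carbinol only through the change in CIP ranking.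

Step 2
Reactants: 3 (3S)-2-methylhept-6-en-3-ol
Product: 4 tert-butyl(dimethyl){[(3S)-2-methylhept-6-en-3-yl]oxy}silane
Conditions: TBSOTf (1.2 equiv), 2,6-lutidine (1.5 equiv), CH2Cl2, 0 °C
Reagents that add atoms: tert-butyldimethylsilyl trifluoromethanesulfonate, CC(C)(C)[Si](C)(C)OS(=O)(=O)C(F)(F)F
Why: Silylation of a hindered secondary alcohol with a silyl triflate and a hindered pyridine base is routine, and the TBS ether is chosen because it survives base, organolithium and heat yet leaves in the final acid step.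

Step 3
Reactants: 4 tert-butyl(dimethyl){[(3S)-2-methylhept-6-en-3-yl]oxy}silane
Product: 5 (4S)-4-(tert-butyldimethylsilyloxy)-5-methylhexanoic acid
Conditions: RuCl3·xH2O (2 mol%), NaIO4 (5 equiv), EtOAc/MeCN/H2O, 0 °C → rt
Reagents that add atoms: sodium periodate, [Na+].[O-]I(=O)(=O)=O; water, O
Why: Oxidative cleavage of a terminal alkene with catalytic RuO4 regenerated by periodate (Sharpless conditions) gives the one-carbon-shorter carboxylic acid directly and leaves the secondary TBS ether and the stereocentre untouched.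

Step 4
Reactants: 6 chloroacetaldehyde dimethyl acetal
Product: 8 methoxyacetylene (methoxyethyne), via sodium methoxyacetylide 7 (not isolated)
Conditions: NaNH2 (3.1 equiv), liq. NH3, −33 °C; evaporate NH3; sat. aq NaCl, −20 °C; distil (bp about 23 °C) into cold Et2O
Reagents that add atoms: none
Why: Twofold base-induced elimination (methanol, then HCl) from the chloroacetal with NaNH2 in liquid ammonia gives the sodium alkynyl ether, which water protonates to the volatile ynol ether, an established preparative procedure.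

Step 5
Reactants: 5 (4S)-4-(tert-butyldimethylsilyloxy)-5-methylhexanoic acid; 8 methoxyacetylene
Product: 11 3-methoxy-4-[(2S)-2-(tert-butyldimethylsilyloxy)-3-methylbutyl]cyclobut-2-en-1-one (C4 epimers), via acid chloride 9 (not isolated), via ketene 10 (not isolated)
Conditions: 1-chloro-N,N,2-trimethylprop-1-en-1-amine (1.05 equiv), CH2Cl2, 0 °C → rt; then added slowly to 8 (3 equiv), Et3N (1.5 equiv), Et2O, 0 °C → rt, sealed flask, 16 h
Reagents that add atoms: none
Why: The chloroenamine makes the acid chloride without releasing HCl, Et3N dehydrochlorinates it to the aldoketene, and the ketene–ynol ether (2+2) cycloaddition joins the ketene carbonyl carbon to the nucleophilic terminal alkyne carbon to give the 3-alkoxy-4-alkylcyclobutenone; the new C4 stereocentre forms without control, which is harmless because this carbon becomes aromatic C6.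

Step 6
Reactants: 12 prenyl bromide; 13 ethynylmagnesium bromide
Product: 14 5-methylhex-4-en-1-yne
Conditions: 13 (2 equiv, 0.5 M in THF), CuCl (5 mol%), THF, 0 → 40 °C; aq NH4Cl; fractional distillation
Reagents that add atoms: none
Why: Copper-catalysed coupling of an alkynyl Grignard reagent with a primary allylic bromide proceeds mainly by direct (alpha) substitution to the skipped enyne, and the excess of acetylide limits double allylation.

Step 7
Reactants: 14 5-methylhex-4-en-1-yne
Product: 17 5-methyl-1-(triisopropylsilyloxy)hex-4-en-1-yne, via lithium acetylide 15 (not isolated), via lithium ynolate 16 (not isolated)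
Conditions: n-BuLi, THF, −78 °C; LiOOt-Bu (from t-BuOOH and LiN(SiMe3)2, THF, −78 °C), −78 → 0 °C; TIPSOTf, −78 → 0 °C
Reagents that add atoms: tert-butyl hydroperoxide, CC(C)(C)OO; triisopropylsilyl trifluoromethanesulfonate, CC(C)[Si](OS(=O)(=O)C(F)(F)F)(C(C)C)C(C)C
Why: Oxidation of a lithium acetylide with lithium tert-butyl peroxide gives the lithium ynolate (Julia ynolate synthesis), which the bulky silyl triflate traps on oxygen to give an isolable triisopropylsilyl ynol ether.

Step 8
Reactants: 11 3-methoxy-4-[(2S)-2-(tert-butyldimethylsilyloxy)-3-methylbutyl]cyclobut-2-en-1-one; 17 5-methyl-1-(triisopropylsilyloxy)hex-4-en-1-yne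
Product: 22 2-[(2S)-2-(tert-butyldimethylsilyloxy)-3-methylbutyl]-3-methoxy-6-(3-methylbut-2-en-1-yl)-5-(triisopropylsilyloxy)phenol, via vinylketene 18 (not isolated), via alkenylcyclobutenone 19 (not isolated), via dienylketene 20 (not isolated), via cyclohexadienone 21 (not isolated)
Conditions: 11 (1.0 equiv), 17 (1.3 equiv), toluene (0.5 M), argon, 80 °C 4 h, then 110 °C 12 h
Reagents that add atoms: none
Why: Conrotatory four-electron opening of 11 (side chain turning outward) gives vinylketene 18, whose ketene C=C adds the siloxyalkyne in a (2+2) cycloaddition to 19; a second, reversible four-electron opening gives dienylketene 20, which undergoes thermal six-electron electrocyclisation to 21 and tautomerises to phenol 22. The closest known reaction type is the Danheiser benzannulation of cyclobutenones with siloxyalkynes. Ring A is closed by the disrotatory six-electron electrocyclisation that re-forms C6–C7, after C7–C8 and C8a–C4a have been made intermolecularly. No stereocentre is created, since C4 of 11 becomes aromatic C6 and the side-chain carbinol is a spectator. The selectivity needed is the orientation of the (2+2) step: the oxygen-polarised ynol ether attacks the ketene carbonyl carbon (future C7) with its prenyl-bearing carbon, so prenyl ends at C8 and the silyloxy group at C8a. The reversibility of the second ring opening funnels material through the dienylketene whose alkenyl group points inward, and the phenol formed is shielded by two ortho chains against acylation by remaining ketene.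

Step 9
Reactants: 22 2-[(2S)-2-(tert-butyldimethylsilyloxy)-3-methylbutyl]-3-methoxy-6-(3-methylbut-2-en-1-yl)-5-(triisopropylsilyloxy)phenol
Product: 23 4-[(2S)-2-(tert-butyldimethylsilyloxy)-3-methylbutyl]-5-methoxy-2-(3-methylbut-2-en-1-yl)benzene-1,3-diol
Conditions: TBAF (1.05 equiv), THF, 0 °C, 15 min; aq NH4Cl
Reagents that add atoms: none
Why: Fluoride cleaves a phenolic silyl ether far faster than a hindered secondary alkyl TBS ether, so one equivalent at 0 °C should unmask only the C8a oxygen (chemoselective desilylation).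

Step 10
Reactants: 23 4-[(2S)-2-(tert-butyldimethylsilyloxy)-3-methylbutyl]-5-methoxy-2-(3-methylbut-2-en-1-yl)benzene-1,3-diol
Product: 24 tert-butyl({(2S)-1-[6-methoxy-2,4-bis(methoxymethoxy)-3-(3-methylbut-2-en-1-yl)phenyl]-3-methylbutan-2-yl}oxy)dimethylsilane
Conditions: NaH (2.5 equiv), MOMCl (2.5 equiv), THF/DMF, 0 °C → rt
Reagents that add atoms: chloromethyl methyl ether, COCCl
Why: Williamson-type O-alkylation of the two sodium phenoxides with the reactive chloromethyl ether protects both phenols as MOM ethers, which withstand butyllithium and turn the C8a oxygen into a strong ortho-director.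

Step 11
Reactants: 25 4-hydroxyphenylacetic acid
Product: 26 2-(4-hydroxyphenyl)-N-methoxy-N-methylacetamide
Conditions: MeNHOMe·HCl, EDC·HCl, HOBt, i-Pr2NEt, CH2Cl2, 0 °C → rt
Reagents that add atoms: N,O-dimethylhydroxylamine hydrochloride, CNOC.Cl
Why: Carbodiimide/HOBt amide coupling of an arylacetic acid with N,O-dimethylhydroxylamine is routine, the amine outcompeting the free phenol for the active ester.

Step 12
Reactants: 26 2-(4-hydroxyphenyl)-N-methoxy-N-methylacetamide
Product: 27 N-methoxy-2-[4-(methoxymethoxy)phenyl]-N-methylacetamide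
Conditions: MOMCl (1.5 equiv), i-Pr2NEt (2 equiv), CH2Cl2, 0 °C → rt
Reagents that add atoms: chloromethyl methyl ether, COCCl
Why: O-Alkylation of a phenol with chloromethyl methyl ether and an amine base is a standard MOM protection that masks the acidic ring-B hydroxyl for the organolithium and acetal steps.

Step 13
Reactants: 24 tert-butyl({(2S)-1-[6-methoxy-2,4-bis(methoxymethoxy)-3-(3-methylbut-2-en-1-yl)phenyl]-3-methylbutan-2-yl}oxy)dimethylsilane; 27 N-methoxy-2-[4-(methoxymethoxy)phenyl]-N-methylacetamide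
Product: 29 1-{3-[(2S)-2-(tert-butyldimethylsilyloxy)-3-methylbutyl]-2-methoxy-4,6-bis(methoxymethoxy)-5-(3-methylbut-2-en-1-yl)phenyl}-2-[4-(methoxymethoxy)phenyl]ethan-1-one, via aryllithium 28 (not isolated)
Conditions: n-BuLi (1.15 equiv), TMEDA (1.2 equiv), THF, −20 → 0 °C, 1 h; then 27 (1.3 equiv), −78 → 0 °C; aq NH4Cl
Reagents that add atoms: none
Why: Directed ortho-metalation removes the only ring hydrogen, C4a–H, which is flanked by the methoxy and methoxymethoxy groups, and the aryllithium acylates the Weinreb amide through a chelated tetrahedral intermediate that prevents over-addition (Weinreb ketone synthesis).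

Step 14
Reactants: 29 the deoxybenzoin of step 13
Product: 30 (2E)-1-{3-[(2S)-2-(tert-butyldimethylsilyloxy)-3-methylbutyl]-2-methoxy-4,6-bis(methoxymethoxy)-5-(3-methylbut-2-en-1-yl)phenyl}-3-(dimethylamino)-2-[4-(methoxymethoxy)phenyl]prop-2-en-1-one
Conditions: Me2NCH(OMe)2 (5 equiv), toluene, 95 °C
Reagents that add atoms: N,N-dimethylformamide dimethyl acetal, COC(OC)N(C)C
Why: Condensation of the doubly activated methylene of a deoxybenzoin with DMF dimethyl acetal gives the enaminone that supplies C2, and with every hydroxyl protected no O-methylation can compete.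

Step 15
Reactants: 30 the enaminone of step 14
Product: 32 7-hydroxy-6-[(2S)-2-hydroxy-3-methylbutyl]-3-(4-hydroxyphenyl)-5-methoxy-8-(3-methylbut-2-en-1-yl)-4H-chromen-4-one, via ring-open hydroxy enaminone 31 (not isolated)
Conditions: HCl (1.25 M in MeOH), MeOH/THF, 40 °C; aq NaHCO3
Reagents that add atoms: none
Why: Acidic methanolysis removes the three MOM acetals and the TBS ether, and the freed C8a phenol adds to the protonated enaminone and expels dimethylamine (addition–elimination, 6-endo closure of ring C), the usual last stage of the deoxybenzoin isoflavone synthesis; the stereocentre is not involved.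

**Compound list**

1 | (R)-2-isopropyloxirane | CC(C)[C@@H]1CO1 | starting material
2 | allylmagnesium bromide | C=CC[Mg]Br | starting material
3 | (3S)-2-methylhept-6-en-3-ol | CC(C)[C@@H](O)CCC=C | intermediate
4 | tert-butyl(dimethyl){[(3S)-2-methylhept-6-en-3-yl]oxy}silane | CC(C)[C@@H](O[Si](C)(C)C(C)(C)C)CCC=C | intermediate
5 | (4S)-4-(tert-butyldimethylsilyloxy)-5-methylhexanoic acid | CC(C)[C@@H](O[Si](C)(C)C(C)(C)C)CCC(=O)O | intermediate
6 | chloroacetaldehyde dimethyl acetal (2-chloro-1,1-dimethoxyethane) | COC(CCl)OC | starting material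
7 | sodium methoxyacetylide | COC#C[Na] | intermediate
8 | methoxyacetylene (methoxyethyne) | COC#C | intermediate
9 | (4S)-4-(tert-butyldimethylsilyloxy)-5-methylhexanoyl chloride | CC(C)[C@@H](O[Si](C)(C)C(C)(C)C)CCC(Cl)=O | intermediate
10 | (4S)-4-(tert-butyldimethylsilyloxy)-5-methylhex-1-en-1-one (aldoketene) | CC(C)[C@@H](O[Si](C)(C)C(C)(C)C)CC=C=O | intermediate
11 | 3-methoxy-4-[(2S)-2-(tert-butyldimethylsilyloxy)-3-methylbutyl]cyclobut-2-en-1-one (C4 epimers) | COC1=CC(=O)C1C[C@H](O[Si](C)(C)C(C)(C)C)C(C)C | intermediate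
12 | prenyl bromide (1-bromo-3-methylbut-2-ene) | CC(C)=CCBr | starting material
13 | ethynylmagnesium bromide | C#C[Mg]Br | starting material
14 | 5-methylhex-4-en-1-yne | CC(C)=CCC#C | intermediate
15 | (5-methylhex-4-en-1-yn-1-yl)lithium | CC(C)=CCC#C[Li] | intermediate
16 | lithium 5-methylhex-4-en-1-yn-1-olate | CC(C)=CCC#CO[Li] | intermediate
17 | 5-methyl-1-(triisopropylsilyloxy)hex-4-en-1-yne | CC(C)=CCC#CO[Si](C(C)C)(C(C)C)C(C)C | intermediate
18 | (3Z,6S)-6-(tert-butyldimethylsilyloxy)-3-methoxy-7-methylocta-1,3-dien-1-one (vinylketene) | O=C=C/C(OC)=C/C[C@H](O[Si](C)(C)C(C)(C)C)C(C)C | intermediate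
19 | 4-[(1Z,4S)-4-(tert-butyldimethylsilyloxy)-1-methoxy-5-methylhex-1-en-1-yl]-2-(3-methylbut-2-en-1-yl)-3-(triisopropylsilyloxy)cyclobut-2-en-1-one (ring C4 epimers) | O=C1C(CC=C(C)C)=C(O[Si](C(C)C)(C(C)C)C(C)C)C1/C(OC)=C/C[C@H](O[Si](C)(C)C(C)(C)C)C(C)C | intermediate
20 | (3E,5Z,8S)-8-(tert-butyldimethylsilyloxy)-5-methoxy-9-methyl-2-(3-methylbut-2-en-1-yl)-3-(triisopropylsilyloxy)deca-1,3,5-trien-1-one (dienylketene) | O=C=C(CC=C(C)C)/C(O[Si](C(C)C)(C(C)C)C(C)C)=C\C(OC)=C\C[C@H](O[Si](C)(C)C(C)(C)C)C(C)C | intermediate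
21 | 6-[(2S)-2-(tert-butyldimethylsilyloxy)-3-methylbutyl]-5-methoxy-2-(3-methylbut-2-en-1-yl)-3-(triisopropylsilyloxy)cyclohexa-2,4-dien-1-one (C6 epimers) | O=C1C(CC=C(C)C)=C(O[Si](C(C)C)(C(C)C)C(C)C)C=C(OC)C1C[C@H](O[Si](C)(C)C(C)(C)C)C(C)C | intermediate
22 | 2-[(2S)-2-(tert-butyldimethylsilyloxy)-3-methylbutyl]-3-methoxy-6-(3-methylbut-2-en-1-yl)-5-(triisopropylsilyloxy)phenol | COc1cc(O[Si](C(C)C)(C(C)C)C(C)C)c(CC=C(C)C)c(O)c1C[C@H](O[Si](C)(C)C(C)(C)C)C(C)C | intermediate
23 | 4-[(2S)-2-(tert-butyldimethylsilyloxy)-3-methylbutyl]-5-methoxy-2-(3-methylbut-2-en-1-yl)benzene-1,3-diol | COc1cc(O)c(CC=C(C)C)c(O)c1C[C@H](O[Si](C)(C)C(C)(C)C)C(C)C | intermediate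
24 | tert-butyl({(2S)-1-[6-methoxy-2,4-bis(methoxymethoxy)-3-(3-methylbut-2-en-1-yl)phenyl]-3-methylbutan-2-yl}oxy)dimethylsilane | COc1cc(OCOC)c(CC=C(C)C)c(OCOC)c1C[C@H](O[Si](C)(C)C(C)(C)C)C(C)C | intermediate
25 | 4-hydroxyphenylacetic acid | OC(=O)Cc1ccc(O)cc1 | starting material
26 | 2-(4-hydroxyphenyl)-N-methoxy-N-methylacetamide | CON(C)C(=O)Cc1ccc(O)cc1 | intermediate
27 | N-methoxy-2-[4-(methoxymethoxy)phenyl]-N-methylacetamide | CON(C)C(=O)Cc1ccc(OCOC)cc1 | intermediate
28 | {3-[(2S)-2-(tert-butyldimethylsilyloxy)-3-methylbutyl]-2-methoxy-4,6-bis(methoxymethoxy)-5-(3-methylbut-2-en-1-yl)phenyl}lithium | COc1c([Li])c(OCOC)c(CC=C(C)C)c(OCOC)c1C[C@H](O[Si](C)(C)C(C)(C)C)C(C)C | intermediate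
29 | 1-{3-[(2S)-2-(tert-butyldimethylsilyloxy)-3-methylbutyl]-2-methoxy-4,6-bis(methoxymethoxy)-5-(3-methylbut-2-en-1-yl)phenyl}-2-[4-(methoxymethoxy)phenyl]ethan-1-one | COc1c(C(=O)Cc2ccc(OCOC)cc2)c(OCOC)c(CC=C(C)C)c(OCOC)c1C[C@H](O[Si](C)(C)C(C)(C)C)C(C)C | intermediate
30 | (2E)-1-{3-[(2S)-2-(tert-butyldimethylsilyloxy)-3-methylbutyl]-2-methoxy-4,6-bis(methoxymethoxy)-5-(3-methylbut-2-en-1-yl)phenyl}-3-(dimethylamino)-2-[4-(methoxymethoxy)phenyl]prop-2-en-1-one | COc1c(C(=O)/C(=C/N(C)C)c2ccc(OCOC)cc2)c(OCOC)c(CC=C(C)C)c(OCOC)c1C[C@H](O[Si](C)(C)C(C)(C)C)C(C)C | intermediate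
31 | (2E)-1-{2,4-dihydroxy-5-[(2S)-2-hydroxy-3-methylbutyl]-6-methoxy-3-(3-methylbut-2-en-1-yl)phenyl}-3-(dimethylamino)-2-(4-hydroxyphenyl)prop-2-en-1-one | COc1c(C(=O)/C(=C/N(C)C)c2ccc(O)cc2)c(O)c(CC=C(C)C)c(O)c1C[C@H](O)C(C)C | intermediate
32 | 7-hydroxy-6-[(2S)-2-hydroxy-3-methylbutyl]-3-(4-hydroxyphenyl)-5-methoxy-8-(3-methylbut-2-en-1-yl)-4H-chromen-4-one | COc1c(C[C@H](O)C(C)C)c(O)c(CC=C(C)C)c2occ(-c3ccc(O)cc3)c(=O)c12 | target

**Step count**

Total: 15 steps. Longest linear sequence: 10 steps (steps 1, 2, 3, 5, 8, 9, 10, 13, 14, 15).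

**Steps most likely to fail**

1. Step 8. The methoxy-substituted vinylketene may be lost to self-condensation or to acylation of the phenol already formed before it meets the alkyne, or the cascade may stall at the alkenylcyclobutenone stage. The fallback builds the same substitution pattern on a preformed arene by two directed metalations; it sets out from 12 and 1 and comes back to the route at 24. Commercial 5-methoxybenzene-1,3-diol (COc1cc(O)cc(O)c1) is protected with MOMCl/NaH to give 1-methoxy-3,5-bis(methoxymethoxy)benzene F1. n-BuLi in THF at 0 °C should metalate between the two MOM ethers to give [4-methoxy-2,6-bis(methoxymethoxy)phenyl]lithium F2, which with catalytic CuBr·SMe2 and 12 gives 5-methoxy-1,3-bis(methoxymethoxy)-2-(3-methylbut-2-en-1-yl)benzene F3. A second metalation (n-BuLi/TMEDA) at one of the two equivalent positions between OMe and OMOM gives [2-methoxy-4,6-bis(methoxymethoxy)-5-(3-methylbut-2-en-1-yl)phenyl]lithium F4. F4 opens 1 at its CH2 in the presence of BF3·OEt2 at −78 °C to give (2S)-1-[6-methoxy-2,4-bis(methoxymethoxy)-3-(3-methylbut-2-en-1-yl)phenyl]-3-methylbutan-2-ol F5. Silylation with TBSOTf/2,6-lutidine then gives 24.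

2. Step 13. The hindered aryllithium may deprotonate the acidic benzylic CH2 of the amide instead of adding to it, which would return 24 unchanged. The fallback replaces acyl substitution by aldehyde addition and oxidation; it sets out from 27 and 28 and comes back at 29. Reduction of 27 with i-Bu2AlH (THF, −78 °C) gives 2-[4-(methoxymethoxy)phenyl]acetaldehyde F6. Addition of 28 at −78 °C, where carbonyl addition should outrun enolisation, gives 1-{3-[(2S)-2-(tert-butyldimethylsilyloxy)-3-methylbutyl]-2-methoxy-4,6-bis(methoxymethoxy)-5-(3-methylbut-2-en-1-yl)phenyl}-2-[4-(methoxymethoxy)phenyl]ethan-1-ol F7 as both carbinol epimers. Oxidation with Dess–Martin periodinane (NaHCO3-buffered, CH2Cl2) gives 29.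

3. Step 5. Evaporative loss of the low-boiling alkyne and dimerisation of the aldoketene may outrun the cycloaddition. The fallback sets out from ketene 10 (generated from 5 as in step 5) and comes back at 11. The ketene is trapped with commercial, higher-boiling ethoxyacetylene (CCOC#C), used in large excess in refluxing Et2O, to give 3-ethoxy-4-[(2S)-2-(tert-butyldimethylsilyloxy)-3-methylbutyl]cyclobut-2-en-1-one F8. The alkoxy group is then exchanged by acid-catalysed addition–elimination in methanol (catalytic pyridinium p-toluenesulfonate, MeOH, 0 °C → rt) to give 11.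

**Further compounds**

F1 | step 8 | 1-methoxy-3,5-bis(methoxymethoxy)benzene | COCOc1cc(OC)cc(OCOC)c1
F2 | step 8 | [4-methoxy-2,6-bis(methoxymethoxy)phenyl]lithium | COCOc1cc(OC)cc(OCOC)c1[Li]
F3 | step 8 | 5-methoxy-1,3-bis(methoxymethoxy)-2-(3-methylbut-2-en-1-yl)benzene | COCOc1cc(OC)cc(OCOC)c1CC=C(C)C
F4 | step 8 | [2-methoxy-4,6-bis(methoxymethoxy)-5-(3-methylbut-2-en-1-yl)phenyl]lithium | COc1cc(OCOC)c(CC=C(C)C)c(OCOC)c1[Li]
F5 | step 8 | (2S)-1-[6-methoxy-2,4-bis(methoxymethoxy)-3-(3-methylbut-2-en-1-yl)phenyl]-3-methylbutan-2-ol | COc1cc(OCOC)c(CC=C(C)C)c(OCOC)c1C[C@H](O)C(C)C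
F6 | step 13 | 2-[4-(methoxymethoxy)phenyl]acetaldehyde | COCOc1ccc(CC=O)cc1
F7 | step 13 | 1-{3-[(2S)-2-(tert-butyldimethylsilyloxy)-3-methylbutyl]-2-methoxy-4,6-bis(methoxymethoxy)-5-(3-methylbut-2-en-1-yl)phenyl}-2-[4-(methoxymethoxy)phenyl]ethan-1-ol (carbinol epimers) | COc1c(C(O)Cc2ccc(OCOC)cc2)c(OCOC)c(CC=C(C)C)c(OCOC)c1C[C@H](O[Si](C)(C)C(C)(C)C)C(C)C
F8 | step 5 | 3-ethoxy-4-[(2S)-2-(tert-butyldimethylsilyloxy)-3-methylbutyl]cyclobut-2-en-1-one (C4 epimers) | CCOC1=CC(=O)C1C[C@H](O[Si](C)(C)C(C)(C)C)C(C)C
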